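**Retrosynthetic overview**
- The strategy rests on the (E)-trisubstituted C2=C3 alkene of the C8 side chain (C1 = ArO–CH2, C8 = terminal =CH2). Its C3 methyl lies cis to the C2–C1 bond, the pattern left by syn methyl–metal addition to a terminal alkyne and capture of the metal by a one-carbon oxygenated electrophile.
- Key disconnection of two bonds (C3–CH3 and C1–C2): silyl-protected (R)-2-methylhept-1-en-6-yn-3-ol, Al(CH3)3 and the aryloxymethyl chloride of ethyl sinapate.
- The enynol comes from pent-4-ynal and isopropenylmagnesium bromide, with a Sharpless kinetic resolution setting C6. The chloride comes from sinapic acid via the ethyl ester and its methylthiomethyl ether.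
- After the coupling, i-Bu2AlH turns the ester into the cinnamyl alcohol and fluoride frees the C6 hydroxyl.
- No ring is formed at any stage; the only ring, the arene, is bought with sinapic acid.

Key step: step 7

Remark on the chemistry: pent-4-ynal and isopropenylmagnesium bromide (solution in THF) are taken as purchased; the carbinol carbon (C6 of the side chain) is R as read from the SMILES, which corresponds to (R)-2-methylhept-1-en-6-yn-3-ol.

**Route**

Step 1
Reactants: 1 pent-4-ynal; 2 isopropenylmagnesium bromide
Product: 3 (±)-2-methylhept-1-en-6-yn-3-ol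
Conditions: THF, −78 → 0 °C; aq. NH4Cl
Reagents that add atoms: none
Why: Grignard 1,2-addition to the aldehyde at −78 °C should be much faster than deprotonation of the terminal alkyne and gives the racemic secondary allylic alcohol, no stereocontrol being sought at this stage.

Step 2
Reactants: 3 (±)-2-methylhept-1-en-6-yn-3-ol
Product: 4 (R)-2-methylhept-1-en-6-yn-3-ol
Conditions: Ti(OiPr)4 (10 mol %), L-(+)-diisopropyl tartrate (15 mol %), t-BuOOH (0.6 equiv), 4 Å molecular sieves, CH2Cl2, −20 °C; chromatography
Reagents that add atoms: none
Why: Sharpless kinetic resolution, in which the titanium tartrate of L-(+)-diisopropyl tartrate should epoxidise the (S)-carbinol much faster (to the erythro epoxy alcohol) and leave the (R)-alcohol that becomes C6 of the target; it is chosen over an enzymatic acylation because the two carbinol substituents are of similar size, and the alkyne is inert to the oxidant.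

Step 3
Reactants: 4 (R)-2-methylhept-1-en-6-yn-3-ol
Product: 5 (R)-tert-butyldimethyl[(2-methylhept-1-en-6-yn-3-yl)oxy]silane
Conditions: t-BuMe2SiCl, imidazole, DMF, 23 °C
Reagents that add atoms: tert-butyldimethylsilyl chloride CC(C)(C)[Si](C)(C)Cl
Why: Imidazole-promoted silylation of a secondary alcohol masks the hydroxyl against Al(CH3)3 and does not touch the stereocentre.

Step 4
Reactants: 6 sinapic acid
Product: 7 ethyl sinapate [ethyl (E)-3-(4-hydroxy-3,5-dimethoxyphenyl)acrylate]
Conditions: EtOH, H2SO4 (cat.), reflux
Reagents that add atoms: ethanol CCO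
Why: Fischer esterification removes the acidic carboxyl proton that would quench the alane and leaves the phenol and the E-alkene unchanged.

Step 5
Reactants: 7 ethyl sinapate; 8 chloromethyl methyl sulfide
Product: 9 ethyl (E)-3-{3,5-dimethoxy-4-[(methylsulfanyl)methoxy]phenyl}acrylate
Conditions: NaH, DMF, 0 °C; then 8, NaI (cat.), 0 → 23 °C
Reagents that add atoms: none
Why: Williamson-type O-alkylation of the sodium phenoxide by the α-chloro sulfide (activated in situ as the iodide) is the standard way to methylthiomethyl ethers of hindered phenols.

Step 6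
Reactants: 9 ethyl (E)-3-{3,5-dimethoxy-4-[(methylsulfanyl)methoxy]phenyl}acrylate
Product: 10 ethyl (E)-3-[4-(chloromethoxy)-3,5-dimethoxyphenyl]acrylate
Conditions: SO2Cl2 (1.0 equiv), CH2Cl2, −40 → 0 °C; then cyclohexene (2 equiv); volatiles off at 0.1 mmHg, residue used crude under argon
Reagents that add atoms: sulfuryl chloride O=S(=O)(Cl)Cl
Why: Chlorinative cleavage of an O,S-acetal, in which sulfur as the most nucleophilic site is chlorinated and the chlorosulfonium ion collapses to the aryloxymethyl chloride, SO2 and CH3SCl, the latter being trapped by cyclohexene before it can add to the cinnamate.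

Step 7
Reactants: 5 (R)-tert-butyldimethyl[(2-methylhept-1-en-6-yn-3-yl)oxy]silane; 11 trimethylaluminium; 10 ethyl (E)-3-[4-(chloromethoxy)-3,5-dimethoxyphenyl]acrylate
Product: 13 ethyl (E)-3-[4-[(2E,6R)-6-(tert-butyldimethylsilyloxy)-3,7-dimethylocta-2,7-dienoxy]-3,5-dimethoxyphenyl]acrylate, via (E)-alkenyldimethylalane 12 (not isolated)
Conditions: Al(CH3)3 (2.5 equiv), Cp2ZrCl2 (0.25 equiv), CH2Cl2, 0 → 23 °C; volatiles off in vacuo; CH2Cl2, −78 °C, then 10 (1.3 equiv), −78 → −20 °C; cold aq. potassium sodium tartrate
Reagents that add atoms: none
Why: Proposed new method: Cp2ZrCl2 and Al(CH3)3 form a methylzirconium–aluminium species that adds CH3 and metal syn across the terminal alkyne of 5, CH3 going to the internal carbon (C3) and the metal, exchanged for aluminium, to the terminal carbon (C2), so that alane 12 is E; the alkenyl–aluminium π bond then attacks the oxocarbenium ion that the Lewis-acidic aluminium releases from chloride 10, and loss of the aluminium fragment forms the C1–C2 bond with retention of geometry. The closest known reaction is the zirconium-catalysed methylalumination of terminal alkynes followed by capture of the alkenylalane with chloromethyl methyl ether to give (E)-allylic methyl ethers; an aryloxymethyl chloride has not been used as the capturing partner, but the aryloxy oxygen, twisted out of conjugation by its two ortho methoxy groups, should still support ionisation. No ring is closed and no stereocentre is created: C6 is carried through unchanged, and the alkene geometry follows from syn addition and retentive substitution. The step needs regioselective methyl delivery (secured by the terminal alkyne), alkenyl in preference to methyl transfer to 10 (secured by the higher reactivity of the sp2 carbon–aluminium bond and by stripping excess Al(CH3)3 before 10 is added), and survival of the enoate, the silyl ether and the 1,1-disubstituted alkene (secured by capture at −78 to −20 °C and by the inertness of non-terminal alkenes to the zirconocene system).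

Step 8
Reactants: 13 ethyl (E)-3-[4-[(2E,6R)-6-(tert-butyldimethylsilyloxy)-3,7-dimethylocta-2,7-dienoxy]-3,5-dimethoxyphenyl]acrylate
Product: 14 (E)-3-[4-[(2E,6R)-6-(tert-butyldimethylsilyloxy)-3,7-dimethylocta-2,7-dienoxy]-3,5-dimethoxyphenyl]prop-2-en-1-ol
Conditions: i-Bu2AlH (2.5 equiv), CH2Cl2, −78 °C; aq. potassium sodium tartrate
Reagents that add atoms: none
Why: i-Bu2AlH reduces the α,β-unsaturated ester by two 1,2-hydride deliveries to the allylic alcohol at low temperature without touching the alkenes, the allyl aryl ether or the silyl ether.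

Step 9
Reactants: 14 (E)-3-[4-[(2E,6R)-6-(tert-butyldimethylsilyloxy)-3,7-dimethylocta-2,7-dienoxy]-3,5-dimethoxyphenyl]prop-2-en-1-ol
Product: 15 (3R,6E)-8-{4-[(E)-3-hydroxyprop-1-enyl]-2,6-dimethoxyphenoxy}-2,6-dimethylocta-1,6-dien-3-ol (target)
Conditions: Bu4NF, THF, 0 → 23 °C
Reagents that add atoms: none
Why: Fluoride-mediated desilylation, driven by the strong Si–F bond, frees the C6 hydroxyl under non-acidic conditions that the allyl aryl ether and the cinnamyl alcohol tolerate, and the stereocentre is not involved.

**Compound list**
1 | pent-4-ynal | C#CCCC=O | starting material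
2 | isopropenylmagnesium bromide [bromo(prop-1-en-2-yl)magnesium] | C=C(C)[Mg]Br | starting material
3 | (±)-2-methylhept-1-en-6-yn-3-ol | C=C(C)C(O)CCC#C | intermediate
4 | (R)-2-methylhept-1-en-6-yn-3-ol | C=C(C)[C@H](O)CCC#C | intermediate
5 | (R)-tert-butyldimethyl[(2-methylhept-1-en-6-yn-3-yl)oxy]silane | C=C(C)[C@H](O[Si](C)(C)C(C)(C)C)CCC#C | intermediate
6 | sinapic acid [(E)-3-(4-hydroxy-3,5-dimethoxyphenyl)acrylic acid] | COc1cc(/C=C/C(=O)O)cc(OC)c1O | starting material
7 | ethyl sinapate [ethyl (E)-3-(4-hydroxy-3,5-dimethoxyphenyl)acrylate] | CCOC(=O)/C=C/c1cc(OC)c(O)c(OC)c1 | intermediate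
8 | chloromethyl methyl sulfide | CSCCl | starting material
9 | ethyl (E)-3-{3,5-dimethoxy-4-[(methylsulfanyl)methoxy]phenyl}acrylate | CSCOc1c(OC)cc(/C=C/C(=O)OCC)cc1OC | intermediate
10 | ethyl (E)-3-[4-(chloromethoxy)-3,5-dimethoxyphenyl]acrylate | ClCOc1c(OC)cc(/C=C/C(=O)OCC)cc1OC | intermediate
11 | trimethylaluminium | C[Al](C)C | starting material
12 | [(1E,5R)-5-(tert-butyldimethylsilyloxy)-2,6-dimethylhepta-1,6-dien-1-yl]dimethylalumane | C=C(C)[C@H](O[Si](C)(C)C(C)(C)C)CC/C(C)=C/[Al](C)C | intermediate
13 | ethyl (E)-3-[4-[(2E,6R)-6-(tert-butyldimethylsilyloxy)-3,7-dimethylocta-2,7-dienoxy]-3,5-dimethoxyphenyl]acrylate | C=C(C)[C@H](O[Si](C)(C)C(C)(C)C)CC/C(C)=C/COc1c(OC)cc(/C=C/C(=O)OCC)cc1OC | intermediate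
14 | (E)-3-[4-[(2E,6R)-6-(tert-butyldimethylsilyloxy)-3,7-dimethylocta-2,7-dienoxy]-3,5-dimethoxyphenyl]prop-2-en-1-ol | C=C(C)[C@H](O[Si](C)(C)C(C)(C)C)CC/C(C)=C/COc1c(OC)cc(/C=C/CO)cc1OC | intermediate
15 | (3R,6E)-8-{4-[(E)-3-hydroxyprop-1-enyl]-2,6-dimethoxyphenoxy}-2,6-dimethylocta-1,6-dien-3-ol (CNP0161487.1) | C=C(C)[C@H](O)CC/C(C)=C/COc1c(OC)cc(/C=C/CO)cc1OC | target

**Step count**
Total: 9 steps. Longest linear sequence: 6 steps (1, 2, 3, 7, 8, 9 from pent-4-ynal; equally 4, 5, 6, 7, 8, 9 from sinapic acid).

**Steps most likely to fail**

Step 7 (bears the new-method label). What may go wrong: transfer of methyl instead of the alkenyl group to the oxocarbenium ion; Lewis-acid cleavage of the aryl–O–CH2 linkage before or after C–C bond formation (the product is an ionisable allylic aryl ether); Prins-type attack on the isopropenyl group; attack of the alane on the enoate. The fallback uses known chemistry, sets out from 5 and comes back at 13. Compound 5 is methylaluminated as before to alane 12. After excess Al(CH3)3 is stripped, n-BuLi (hexane/THF, −78 → 0 °C) should convert 12 into lithium alkenyl(butyl)dimethylaluminate F1, whose alkenyl group adds to paraformaldehyde to give, after hydrolysis, (2E,6R)-6-(tert-butyldimethylsilyloxy)-3,7-dimethylocta-2,7-dien-1-ol F2. CBr4/PPh3 (CH2Cl2, 0 °C, Appel reaction) should turn F2 into the allylic bromide tert-butyl{[(3R,6E)-8-bromo-2,6-dimethylocta-1,6-dien-3-yl]oxy}dimethylsilane F3. K2CO3 in DMF should then alkylate phenol 7 with F3 (Williamson etherification) to give 13. The C1–C2 bond is then made with formaldehyde and the aryl–O–C1 bond by SN2 displacement, so no oxocarbenium ion meets the alane.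

Step 6. What may go wrong: chlorination or sulfenylation of the electron-rich arene or of the cinnamate alkene, and hydrolysis of the moisture-sensitive chloride during isolation. The fallback sets out from 7 and comes back at 10. The sodium phenoxide of 7 (NaH, THF) is alkylated with a large excess of bromochloromethane at 0 → 23 °C. Bromide is displaced in preference to chloride, and the two ortho methoxy groups together with the excess dihalide should hold back the second displacement to the bis(aryloxy)methane, as is established for 2,6-disubstituted phenols. Compound 9 and the sulfur chemistry are bypassed, and no compound outside the list is made (F0).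

Step 2. What may go wrong: an insufficient rate difference between the enantiomers, or loss of the volatile alcohol during separation from the epoxy alcohol, giving low enantiomeric purity or low recovery. The fallback sets out from 3 and comes back at 4. Dess–Martin periodinane (CH2Cl2, 0 °C) oxidises 3 to 2-methylhept-1-en-6-yn-3-one F4. F4 is reduced with catecholborane and (S)-1-methyl-3,3-diphenyltetrahydro-1H,3H-pyrrolo[1,2-c][1,3,2]oxazaborole (10 mol %) in toluene at −78 °C (Corey–Bakshi–Shibata reduction). The α-branched isopropenyl group should act as the large substituent, so that hydride delivery gives the (R)-alcohol 4, and all of the material rather than half is carried forward.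

Further compounds
F1 | step 7 | lithium [(1E,5R)-5-(tert-butyldimethylsilyloxy)-2,6-dimethylhepta-1,6-dien-1-yl](butyl)dimethylaluminate | [Li+].CCCC[Al-](C)(C)/C=C(\C)CC[C@@H](O[Si](C)(C)C(C)(C)C)C(C)=C
F2 | step 7 | (2E,6R)-6-(tert-butyldimethylsilyloxy)-3,7-dimethylocta-2,7-dien-1-ol | C=C(C)[C@H](O[Si](C)(C)C(C)(C)C)CC/C(C)=C/CO
F3 | step 7 | tert-butyl{[(3R,6E)-8-bromo-2,6-dimethylocta-1,6-dien-3-yl]oxy}dimethylsilane | C=C(C)[C@H](O[Si](C)(C)C(C)(C)C)CC/C(C)=C/CBr
F0 | step 6 | none | none
F4 | step 2 | 2-methylhept-1-en-6-yn-3-one | C=C(C)C(=O)CCC#C
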